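The dihydrofuran ring (O1, C2, C3, C3a, C7a) is cut at O1–C2. C2 is allylic to the isopropenyl group, and the C3 ester oxygen is 1,5-related to O1 through C3–C3a–C7a. The precursor is therefore an isomer of the target: a (2R,3R)-trans aryl isopropenyl oxirane whose ortho phenol oxygen carries the angeloyl group. It comes in one step from the aldehyde and a chiral methallyl sulfonium ylide. With Pd(0) the vinyl oxirane ionises, the C3 alkoxide takes the angeloyl group from O1, and the freed phenoxide closes on C2 of the π-allyl unit with net retention. This gives the cis target without protecting groups or late esterification.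

Key step: step 6

Assumptions: 1, 3, 6, 8 and 9 are taken as catalogue compounds; the ylide from (1R,4R,5R)-8 is taken to give the (R,R)-oxirane, and if the sense of induction proves opposite, the equally available enantiomer of 8 is used in the same way.

Step 1
Reactants: 1 2-hydroxy-3,4-dimethoxybenzaldehyde
Product: 2 2-hydroxy-5-iodo-3,4-dimethoxybenzaldehyde
Conditions: NIS (1.05 equiv), TFA (10 mol%), MeCN, 0 °C to rt
Reagents that add atoms: N-iodosuccinimide, O=C1CCC(=O)N1I
Why: Electrophilic aromatic iodination; C5 is para to the free OH, ortho to the 4-OMe and meta to the formyl group, so all directing effects converge there and C6 should stay untouched.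

Step 2
Reactants: 2 2-hydroxy-5-iodo-3,4-dimethoxybenzaldehyde; 3 tributyl(1-ethoxyvinyl)stannane
Product: 5 5-acetyl-2-hydroxy-3,4-dimethoxybenzaldehyde, via aryl enol ether 4 (not isolated)
Conditions: PdCl2(PPh3)2 (5 mol%), 3 (1.3 equiv), toluene, 100 °C; then 1 M aq. HCl, THF, rt
Reagents that add atoms: water, O
Why: Stille coupling of the aryl iodide with an acetyl-anion equivalent tolerates the hydrogen-bonded phenol and the aldehyde, and dilute acid hydrolyses the aryl enol ether 4 to the methyl ketone.

Step 3
Reactants: 5 5-acetyl-2-hydroxy-3,4-dimethoxybenzaldehyde; 6 angelic anhydride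
Product: 7 4-acetyl-6-formyl-2,3-dimethoxyphenyl (Z)-2-methylbut-2-enoate
Conditions: Cs2CO3 (1.1 equiv), MeCN, 0 °C to rt
Reagents that add atoms: none
Why: O-acylation of the caesium phenoxide (an acidic phenol, ortho to CHO and para to Ac) with the symmetrical anhydride needs neither a nucleophilic catalyst nor an acid chloride, the two usual causes of Z-to-E isomerisation of angelates.

Step 4
Reactants: 8 (1R,4R,5R)-isothiocineole; 9 3-bromo-2-methylpropene
Product: 10 S-(2-methylallyl)isothiocineolium triflate
Conditions: LiOTf (5 equiv), CH2Cl2/H2O, rt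
Reagents that add atoms: lithium trifluoromethanesulfonate, [Li+].[O-]S(=O)(=O)C(F)(F)F
Why: SN2 S-alkylation of the bicyclic thioether by the allylic bromide with bromide-to-triflate exchange in the two-phase medium; only the less hindered sulfur lone pair is expected to react, giving one sulfonium diastereomer.

Step 5
Reactants: 7 4-acetyl-6-formyl-2,3-dimethoxyphenyl (Z)-2-methylbut-2-enoate; 10 S-(2-methylallyl)isothiocineolium triflate
Product: 12 4-acetyl-2,3-dimethoxy-6-[(2R,3R)-3-(prop-1-en-2-yl)oxiran-2-yl]phenyl (Z)-2-methylbut-2-enoate, via sulfonium ylide 11 (not isolated)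
Conditions: 10, KHMDS (1.0 equiv), THF, −78 °C; then 7, −78 to −40 °C; chromatography on Et3N-deactivated silica
Reagents that add atoms: none
Why: Asymmetric Johnson–Corey–Chaykovsky epoxidation with a chiral semistabilised ylide: the rigid sulfide fixes the ylide conformation and shields one face (sets the future C2), the anti betaine closes while the syn betaine reverts (trans oxirane, sets the future C3), the aldehyde should outrun the aryl ketone and the hindered aryl ester at −78 °C, and the minor cis oxirane is removed by chromatography.

Step 6
Reactants: 12 4-acetyl-2,3-dimethoxy-6-[(2R,3R)-3-(prop-1-en-2-yl)oxiran-2-yl]phenyl (Z)-2-methylbut-2-enoate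
Product: 15 (2R,3R)-5-acetyl-6,7-dimethoxy-2-(prop-1-en-2-yl)-2,3-dihydro-1-benzofuran-3-yl (Z)-2-methylbut-2-enoate, via allylpalladium alkoxide zwitterion 13 (not isolated), via allylpalladium phenoxide zwitterion 14 (not isolated)
Conditions: Pd2(dba)3·CHCl3 (2.5 mol%), dppe (6 mol%), THF, 0 °C to rt
Reagents that add atoms: none
Why: Proposed new method: Pd(0) ionises the allylic C–O bond of the vinyl oxirane with inversion to the η3-(2-methylallyl)palladium alkoxide 13, whose C3 alkoxide attacks the neighbouring aryl ester through a six-membered tetrahedral intermediate and keeps the angeloyl group because the p-acetylphenoxide is by far the better leaving group, which unmasks phenoxide 14. The closest known reaction types are the Tsuji–Trost opening of vinyl epoxides in which the freed alkoxide first adds to CO2 or an isocyanate and the new nucleophile closes on the proximal allyl carbon with net retention, and the Pd-catalysed cyclisation of 4-(2-hydroxyaryl)-2-methylbut-2-enyl carbonates to 2-isopropenyl-2,3-dihydrobenzofurans; only the O-to-O acyl shift as relay is new. The ring O1–C2–C3–C3a–C7a closes by 5-exo attack of O1 on the internal allyl terminus C2 anti to palladium, which should be kinetically preferred to 7-endo attack on the CH2 terminus. C3 keeps its C–O bond throughout and stays R, while C2 is formed by double inversion, so O1 takes the place of the oxirane oxygen and the trans-(R,R)-oxirane maps onto the cis-(2R,3R)-product. Capture must be faster than face exchange of the allyl unit through its CH2 terminus, than hydride or proton shifts of 13 and than re-ionisation of the allyl aryl ether 15; both capture events are intramolecular, and a halide-free catalyst, a chelating diphosphine, a weakly coordinating solvent and low temperature slow the competing processes.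

Compound list
1 | 2-hydroxy-3,4-dimethoxybenzaldehyde | O=Cc1ccc(OC)c(OC)c1O | starting material
2 | 2-hydroxy-5-iodo-3,4-dimethoxybenzaldehyde | O=Cc1cc(I)c(OC)c(OC)c1O | intermediate
3 | tributyl(1-ethoxyvinyl)stannane | C=C(OCC)[Sn](CCCC)(CCCC)CCCC | starting material
4 | 5-(1-ethoxyvinyl)-2-hydroxy-3,4-dimethoxybenzaldehyde (not isolated) | C=C(OCC)c1cc(C=O)c(O)c(OC)c1OC | intermediate
5 | 5-acetyl-2-hydroxy-3,4-dimethoxybenzaldehyde | CC(=O)c1cc(C=O)c(O)c(OC)c1OC | intermediate
6 | angelic anhydride, (Z)-2-methylbut-2-enoic anhydride | C/C=C(/C)C(=O)OC(=O)/C(C)=C\C | starting material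
7 | 4-acetyl-6-formyl-2,3-dimethoxyphenyl (Z)-2-methylbut-2-enoate | CC(=O)c1cc(C=O)c(OC(=O)/C(C)=C\C)c(OC)c1OC | intermediate
8 | (1R,4R,5R)-4,7,7-trimethyl-6-thiabicyclo[3.2.1]octane (isothiocineole) | C[C@@H]1CC[C@@H]2C[C@H]1SC2(C)C | starting material
9 | 3-bromo-2-methylpropene (methallyl bromide) | C=C(C)CBr | starting material
10 | (1R,4R,5R)-4,7,7-trimethyl-6-(2-methylprop-2-en-1-yl)-6-thiabicyclo[3.2.1]octan-6-ium triflate (allyl group on the less hindered sulfur lone pair; sulfur configuration not written) | C[C@@H]1CC[C@@H]2C[C@H]1[S+](CC(C)=C)C2(C)C.[O-]S(=O)(=O)C(F)(F)F | intermediate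
11 | 2-methylallylide of 10 (not isolated) | C[C@@H]1CC[C@@H]2C[C@H]1[S+]([CH-]C(C)=C)C2(C)C | intermediate
12 | 4-acetyl-2,3-dimethoxy-6-[(2R,3R)-3-(prop-1-en-2-yl)oxiran-2-yl]phenyl (Z)-2-methylbut-2-enoate (trans oxirane) | C=C(C)[C@H]1O[C@@H]1c2cc(C(C)=O)c(OC)c(OC)c2OC(=O)/C(C)=C\C | intermediate
13 | η3-allylpalladium alkoxide zwitterion, aryl angelate intact (drawn as the η1 form, diphosphine omitted; not isolated) | CC(C[Pd+])=C[C@H]([O-])c1cc(C(C)=O)c(OC)c(OC)c1OC(=O)/C(C)=C\C | intermediate
14 | η3-allylpalladium phenoxide zwitterion after the acyl shift (drawn as the η1 form, diphosphine omitted; not isolated) | CC(C[Pd+])=C[C@H](OC(=O)/C(C)=C\C)c1cc(C(C)=O)c(OC)c(OC)c1[O-] | intermediate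
15 | (2R,3R)-5-acetyl-6,7-dimethoxy-2-(prop-1-en-2-yl)-2,3-dihydro-1-benzofuran-3-yl (Z)-2-methylbut-2-enoate (2,3-cis) | C=C(C)[C@H]1Oc2c(cc(C(C)=O)c(OC)c2OC)[C@H]1OC(=O)/C(C)=C\C | target

Total step count: 6. Longest linear sequence: 5 (steps 1, 2, 3, 5, 6).

Steps most likely to fail

Step 6 (labelled step). The alkoxide of the opened oxirane may be lost to proton or hydride shifts before the acyl shift takes place. Face exchange of the allyl unit through its CH2 terminus may also scramble C2. The fallback uses known reactions and runs from 12 back to 15 by taking the relay apart.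
- Mild methanolysis of the activated aryl ester (K2CO3 cat., MeOH, 0 °C, then AcOH) gives the free phenol oxirane F1.
- The established Pd(0)-catalysed intramolecular addition of a phenol to a vinyl oxirane (Tsuji–Trost etherification) then gives the cis alcohol F2. It is run with the matched enantiomer of the DACH-phenyl diphosphine, so that the ligand rather than the memory of the oxirane fixes C2.
- Yamaguchi-type esterification with angelic acid (2,4,6-trichlorobenzoyl chloride, Et3N, toluene, 80 °C), a protocol known to conserve the Z geometry, gives 15.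

Step 5. With this electron-poor, doubly ortho-substituted aldehyde, both betaines may form irreversibly, which would lower the trans/cis ratio and the enantiomeric purity. The ylide may also attack the aryl ester. A betaine diverted by acyl shift and phenoxide displacement of the sulfide would converge on 15 itself. The fallback runs from 7 back to 12, making the C2–C3 bond as an alkene and oxidising it afterwards.
- Aldehyde-selective Takai olefination (CrCl2, CHI3, THF, 0 °C) gives the (E)-vinyl iodide F3.
- Stille coupling with tributyl(isopropenyl)stannane gives the (E)-diene F4.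
- Shi epoxidation with the D-fructose-derived ketone gives 12. It is run with Oxone, buffered near pH 8 to spare the aryl ester, in MeCN/water at 0 °C. This reagent oxidises the trans-disubstituted alkene in preference to the 1,1-disubstituted one and delivers (R,R)-oxiranes from trans alkenes.

Step 3. Acylation of a hydrogen-bonded phenol flanked by two ortho substituents may be slow, leaving time for Z-to-E isomerisation of the angeloyl unit. The fallback runs from 5 back to 7 and builds the ester carbonyl by carbonylation instead of acyl transfer. Pd-catalysed phenoxycarbonylation of (Z)-2-bromobut-2-ene with CO and 5 (Pd(OAc)2, Xantphos, Et3N, CO 1 atm, toluene, 80 °C) proceeds with retention of the alkene geometry in oxidative addition and CO insertion. No new compound is made (F0).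

Further compounds
F1 | step 6 | 1-{4-hydroxy-2,3-dimethoxy-5-[(2R,3R)-3-(prop-1-en-2-yl)oxiran-2-yl]phenyl}ethan-1-one | C=C(C)[C@H]1O[C@@H]1c2cc(C(C)=O)c(OC)c(OC)c2O
F2 | step 6 | 1-[(2R,3R)-3-hydroxy-6,7-dimethoxy-2-(prop-1-en-2-yl)-2,3-dihydro-1-benzofuran-5-yl]ethan-1-one | C=C(C)[C@H]1Oc2c(cc(C(C)=O)c(OC)c2OC)[C@H]1O
F3 | step 5 | 4-acetyl-6-[(E)-2-iodoethenyl]-2,3-dimethoxyphenyl (Z)-2-methylbut-2-enoate | I/C=C/c1cc(C(C)=O)c(OC)c(OC)c1OC(=O)/C(C)=C\C
F4 | step 5 | 4-acetyl-2,3-dimethoxy-6-[(E)-3-methylbuta-1,3-dien-1-yl]phenyl (Z)-2-methylbut-2-enoate | C=C(C)/C=C/c1cc(C(C)=O)c(OC)c(OC)c1OC(=O)/C(C)=C\C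
F0 | step 3 | none | none
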